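All runs were generated by integration for an exercise; the scatter is artificial.

Begin at the early readings of the two earlier runs, north-east and north-west, where substrate met coupling partner fed over 20 h. At 0.833 d, the end of the feed, north-east still showed 82.2% substrate and north-west 86.5%. North-west took 3.16 times the substrate, and the percentage gone by then, north-east over north-west, stands at a ratio of 1.32. So read the early percentage loss as following [coupling partner], dosed alike in both, and not [substrate].

Then watch the runs part: at 4.00 d north-east has 44.5% target and north-west 26.5%. So carry the cover, the partner charge over the substrate charge: 1.32 in north-east, 0.417 in north-west. Between these runs, each doubling of cover brought 11 percentage points of target; use this doubling gain with partner charge, feed and time held as here.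

| setting | north-east | north-west | cedar | maple | oak |
|---|---|---|---|---|---|
| substrate | 0.19 M | 0.60 M | 0.15 M | 0.25 M | 0.40 M |
| coupling partner | 0.25 M (fed, over 20 h) | 0.25 M (fed, over 20 h) | 0.250 M (fed, over 20 h) | 0.250 M (fed, over 20 h) | 0.250 M (fed, over 20 h) |
| remark | run made earlier; the fed solution adds 0.50 times the starting volume | run made earlier; the fed solution adds 0.50 times the starting volume | the fed solution adds 0.50 times the starting volume | the fed solution adds 0.50 times the starting volume | the fed solution adds 0.50 times the starting volume |
| time |  |  | 4.0 d | 4.0 d | 4.0 d |

| run | time / d | target / % | substrate / % |
|---|---|---|---|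
| north-east | 0.250 | 1.9 | 97.9 |
| north-east | 0.833 | 12.4 | 82.2 |
| north-east | 1.25 | 20.2 | 69.5 |
| north-east | 2.00 | 30.6 | 56.8 |
| north-east | 3.00 | 39.1 | 44.8 |
| north-east | 4.00 | 44.5 | 36.9 |
| north-west | 0.250 | 2.7 | 98.4 |
| north-west | 0.833 | 10.5 | 86.5 |
| north-west | 1.25 | 15.5 | 78.6 |
| north-west | 2.00 | 22.4 | 73.5 |
| north-west | 3.00 | 23.3 | 69.2 |
| north-west | 4.00 | 26.5 | 66.8 |

(each reading ± 0.5 percentage points)

- charges are per starting volume, the dose included; the dosed solution carries all of it
- the earlier runs were read with a standard deviation of 0.5 percentage points
- a reading or a percentage of target counts all its forms, free or not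
- "hardly changes" means that all values lie within two and a half points (for a concentration: within two and a half percent of the largest)

- amount of target at the end, in percent of the substrate charged for cedar, maple, oak, in this order
- the course of these numbers from the first flask to the last (rises all the way / falls, then rises / rises, then falls / falls all the way / hardly changes)

You take over cedar, maple and oak, with covers 1.67, 1.00 and 0.625; in oak the partner is the limiting reagent. My own reckoning from the gain gives 48.2%, 40.2% and 32.8% target at 4.0 d. Trust cedar's number least, since its cover lies beyond both runs. Expect substrate still present, as in the runs, which kept 36.9% and 66.8% at 4.00 d. Add neither partner nor substrate, for each cover stands on those charges.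

The forecast says 46%, 42% and 34%, course falls all the way: “The percentage falls all the way, because the partner is increasingly limiting.” Mine shares that course, but stands higher for cedar and lower for maple and oak.

The flasks gave 46.4%, 40.8% and 33.4%, course falls all the way, so the forecast held.

    substrate + coupling partner → target (k = 0.0830 M⁻¹ h⁻¹)
    substrate + 2 coupling partner → side product (k = 0.351 M⁻² h⁻¹)
    crystals ⇌ target, rate k3*(cs3 - [target]) while solid is left; crystals form when [target] > cs3 (solubility = 13.0 mM, k = 0.437 h⁻¹)

The doubling gain gave oak 32.8% against 33.4%, maple 40.2% against 40.8%, and cedar 48.2% against 46.4%. Target counts crystals, 28.3% of oak's 33.4%, and the ceiling on dissolved target makes no difference to that number. In cedar the side step came first, its turnover up to the asked time half done by 1.28 d, and crystal growth followed, half done by 1.93 d, while coupling partner went from 85.5% of its charge at the end of the feed, 0.833 d, to 46.9% at 4.00 d. In oak both steps ran while coupling partner went from 68.7% of its charge at the end of the feed, 0.833 d, to 13.9% at 4.00 d, when 56.4% of the substrate remained.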